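**Plan**

- The eight phenols are carried as methyl ethers. The first cut is the C2–C3 bond of the 2,3-dihydrobenzofuran: C3 carries the benzofuran benzene ring and a resorcinol ring (a diaryl carbene carbon), C2 carries O1 and the 4-oxyphenyl ring (an ArO–CH2–Ar ether C–H), and the two sit 1,5 to each other across the benzene ring and O1.
- Further cuts: the aryl–C(=O) bond of the resulting diaryl ketone, the exocyclic C1=CH bond of the indane (indanone + benzylic Grignard reagent), the C2–aryl bond (ketone α-arylation) and the C1–C2 bond of the indanone (alkene hydroacylation).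
- Forward order: indanone ring, then the E-benzylidene link to the second benzene ring, then the diaryl ketone, and last the dihydrofuran ring.
- Stereochemistry: indane C3 comes from the chiral Rh–BINAP hydroacylation catalyst and indane C2 (trans) from thermodynamic control in the α-arylation. The alkene geometry comes from a syn-elimination that can only go exocyclic. Dihydrofuran C3 and C2 (cis) come from the chiral dirhodium carboxylate, and C2 is then equilibrated to trans in the BBr3 step.

Key step: step 11

Assumption: (S)-BINAP in step 2 and Rh2(R-PTAD)4 in step 11 are taken to give the absolute configurations drawn; if the sense of induction proves opposite for either substrate, the mirror-image ligand is used and nothing else changes.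

**Route**

Step 1
Reactants: 1 2-bromo-3,5-dimethoxybenzaldehyde; 2 2-[1-(4-methoxyphenyl)ethenyl]-4,4,5,5-tetramethyl-1,3,2-dioxaborolane
Product: 3 3,5-dimethoxy-2-[1-(4-methoxyphenyl)ethenyl]benzaldehyde
Conditions: Pd(OAc)2 (3 mol%), SPhos (6 mol%), K3PO4, toluene/H2O, 90 °C
Reagents that add atoms: none
Why: Suzuki–Miyaura coupling; the bulky biarylphosphine should allow coupling at the di-ortho-substituted aryl bromide, and the aldehyde is inert to these conditions.

Step 2
Reactants: 3 3,5-dimethoxy-2-[1-(4-methoxyphenyl)ethenyl]benzaldehyde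
Product: 4 (3S)-4,6-dimethoxy-3-(4-methoxyphenyl)-2,3-dihydro-1H-inden-1-one
Conditions: [Rh(nbd)2]BF4 (5 mol%), (S)-BINAP (5.5 mol%), H2 purge then argon, CH2Cl2, rt
Reagents that add atoms: none
Why: Rh-catalysed intramolecular alkene hydroacylation (acyl–Rh–H formation, hydride insertion into the 1,1-diarylethene, reductive elimination to the five-membered ketone); the substituent on the inner vinyl carbon suppresses dimerisation, and C3 is set by the BINAP ligand in the hydride-insertion step.

Step 3
Reactants: 4 (3S)-4,6-dimethoxy-3-(4-methoxyphenyl)-2,3-dihydro-1H-inden-1-one; 5 1-bromo-3,5-dimethoxybenzene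
Product: 6 (2S,3S)-2-(3,5-dimethoxyphenyl)-4,6-dimethoxy-3-(4-methoxyphenyl)-2,3-dihydro-1H-inden-1-one
Conditions: Pd(OAc)2 (5 mol%), P(t-Bu)3·HBF4 (10 mol%), NaOt-Bu, toluene, 70 °C, argon
Reagents that add atoms: none
Why: Buchwald–Hartwig-type ketone α-arylation at the only enolisable position; the acidic C2–H equilibrates under the basic conditions so the new aryl group should settle trans to the C3 aryl group, while C3 itself is not acidic and keeps its configuration.

Step 4
Reactants: 7 3-bromo-4-hydroxybenzaldehyde; 8 4-methoxybenzyl chloride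
Product: 9 3-bromo-4-[(4-methoxyphenyl)methoxy]benzaldehyde
Conditions: K2CO3, DMF, 50 °C
Reagents that add atoms: none
Why: Williamson ether synthesis on an acidic phenol with a reactive benzylic chloride; it installs the ArO–CH2–Ar unit that later becomes C2 of the dihydrofuran with its aryl group.

Step 5
Reactants: 9 3-bromo-4-[(4-methoxyphenyl)methoxy]benzaldehyde
Product: 10 {3-bromo-4-[(4-methoxyphenyl)methoxy]phenyl}methanol
Conditions: NaBH4, MeOH/THF, 0 °C
Reagents that add atoms: none
Why: Borohydride reduction of an aryl aldehyde; the aryl bromide and the benzyl aryl ether are inert.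

Step 6
Reactants: 10 {3-bromo-4-[(4-methoxyphenyl)methoxy]phenyl}methanol
Product: 12 {3-bromo-4-[(4-methoxyphenyl)methoxy]phenyl}methyl chloride, via benzylic mesylate 11 (not isolated)
Conditions: MsCl, Et3N, CH2Cl2, 0 °C → rt
Reagents that add atoms: methanesulfonyl chloride, CS(=O)(=O)Cl
Why: Mesylation followed by in situ chloride displacement, which is fast for a benzylic mesylate carrying a para-alkoxy group; no acid is present that could cleave the benzyl aryl ether.

Step 7
Reactants: 12 {3-bromo-4-[(4-methoxyphenyl)methoxy]phenyl}methyl chloride; 6 (2S,3S)-2-(3,5-dimethoxyphenyl)-4,6-dimethoxy-3-(4-methoxyphenyl)-2,3-dihydro-1H-inden-1-one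
Product: 14 (1R,2S,3S)-1-benzyl-2,3-diarylindan-1-ol (full name in the list), via benzylmagnesium chloride 13 (not isolated)
Conditions: Mg turnings, THF, 0 °C; then 6, LaCl3·2LiCl, THF, −78 → 0 °C; aq. NH4Cl
Reagents that add atoms: none
Why: Magnesium inserts into the benzylic C–Cl bond much faster than into the aryl C–Br bond at 0 °C, and the lanthanum-promoted Grignard 1,2-addition should outrun enolisation of the acidic 2-aryl ketone; attack anti to the C2 aryl group should place the new hydroxyl cis to that aryl group (C1 is removed in step 8).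

Step 8
Reactants: 14 (1R,2S,3S)-1-benzyl-2,3-diarylindan-1-ol
Product: 15 (1E,2S,3S)-1-{3-bromo-4-[(4-methoxyphenyl)methoxy]benzylidene}-2-(3,5-dimethoxyphenyl)-4,6-dimethoxy-3-(4-methoxyphenyl)-2,3-dihydro-1H-indene
Conditions: Burgess reagent (methyl N-(triethylammoniosulfonyl)carbamate), toluene, 50 °C
Reagents that add atoms: none
Why: Burgess dehydration by intramolecular syn-elimination: because the hydroxyl is trans to the C2 hydrogen, only the exocyclic benzylic hydrogens can reach the sulfamate, so the double bond should form outside the ring and leave C2 untouched; the E isomer (aryl away from the peri C7–H) is the less strained transition state and product, and the neutral conditions spare the benzyl aryl ether.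

Step 9
Reactants: 15 E-benzylidene-indane aryl bromide; 16 N,3,5-trimethoxy-N-methylbenzamide
Product: 18 diaryl ketone (3,5-dimethoxyphenyl)(aryl)methanone (full name in the list), via aryllithium 17 (not isolated)
Conditions: n-BuLi, THF, −78 °C; then 16, −78 → 0 °C; aq. NH4Cl
Reagents that add atoms: none
Why: Bromine–lithium exchange at −78 °C is faster than deprotonation of the benzylic C–H bonds, and the Weinreb ketone synthesis stops at the ketone because the chelated tetrahedral intermediate survives until work-up.

Step 10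
Reactants: 18 diaryl ketone
Product: 19 hydrazone of ketone 18 (C=N isomer mixture, both serve)
Conditions: N2H4·H2O (excess), AcOH (cat.), EtOH, 80 °C, argon
Reagents that add atoms: hydrazine (used as the monohydrate), NN
Why: Hydrazone condensation of a hindered benzophenone under acid catalysis; the trisubstituted alkene and the ethers are inert, and argon excludes diimide formation.

Step 11
Reactants: 19 hydrazone of ketone 18
Product: 21 (2S,3R)-cis-2,3-diaryl-2,3-dihydrobenzofuran octamethyl ether (full name in the list), via diaryldiazomethane 20 (not isolated)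
Conditions: MnO2 (activated), MeCN, 0 °C, filtration through Celite; then Rh2(R-PTAD)4 (1 mol%; PTAD = (1-adamantyl)(phthalimido)acetate), MeCN, 0 °C → rt
Reagents that add atoms: none
Why: MnO2 dehydrogenates the hydrazone to the diaryldiazomethane 20, which Rh2(R-PTAD)4 converts with loss of N2 into a donor/donor rhodium carbene at the carbon flanked by the two aryl rings. The carbene inserts into the C–H bond of the ArO–CH2–Ar group lying 1,5 to it through an asynchronous, hydride-transfer-like three-centre transition state; the closest known reaction type is the enantioselective intramolecular C–H insertion of donor/donor carbenes into benzyl aryl ethers to give 2,3-diaryl-2,3-dihydrobenzofurans. The five-membered oxygen ring closes by this 1,5-insertion (formally a 5-exo closure onto the ether carbon), forming the C3–C2 bond. Both new stereocentres, C3 (the former carbene carbon) and C2 (the former OCH2), are set by the chiral carboxylate ligands of the dirhodium catalyst, which should give the cis-2,3-diaryl ring in one absolute sense; the indane centres are too remote to interfere. The step needs chemoselectivity for this insertion over alkene cyclopropanation, azine formation and attack on other C–H bonds: the only C–H within reach of a five-membered transition state is activated by both the ether oxygen and the 4-methoxyphenyl ring, the alkene sits para to the ether oxygen and cannot reach the carbene, the methoxy groups of the carbene aryl ring are meta, and a donor/donor carbene is too weakly electrophilic for fast intermolecular reactions.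

Step 12
Reactants: 21 (2S,3R)-cis-dihydrobenzofuran octamethyl ether
Product: 23 target octaphenol CNP0184753.1, via trans octamethyl ether 22 (not isolated)
Conditions: BBr3 (excess), CH2Cl2, −78 °C → rt; then H2O
Reagents that add atoms: none
Why: Boron tribromide ether cleavage: at low temperature the Lewis acid should reversibly ionise the benzylic C2–O bond (cation stabilised by the 4-methoxyphenyl ring) and reclosure should funnel the cis ring to the thermodynamically preferred trans ring by inversion at C2 only, leaving C3 and the absolute configuration untouched; on warming the same reagent cleaves the eight aryl methyl ethers, a reaction type established for permethylated benzylidene-indane and 2,3-diaryl-dihydrobenzofuran stilbenoids.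

**Compound list**

1 | 2-bromo-3,5-dimethoxybenzaldehyde | O=Cc1cc(OC)cc(OC)c1Br | starting material
2 | 2-[1-(4-methoxyphenyl)ethenyl]-4,4,5,5-tetramethyl-1,3,2-dioxaborolane | C=C(B1OC(C)(C)C(C)(C)O1)c1ccc(OC)cc1 | starting material
3 | 3,5-dimethoxy-2-[1-(4-methoxyphenyl)ethenyl]benzaldehyde | O=Cc1cc(OC)cc(OC)c1C(=C)c1ccc(OC)cc1 | intermediate
4 | (3S)-4,6-dimethoxy-3-(4-methoxyphenyl)-2,3-dihydro-1H-inden-1-one | COc1ccc([C@H]2c3c(OC)cc(OC)cc3C(=O)C2)cc1 | intermediate
5 | 1-bromo-3,5-dimethoxybenzene | COc1cc(Br)cc(OC)c1 | starting material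
6 | (2S,3S)-2-(3,5-dimethoxyphenyl)-4,6-dimethoxy-3-(4-methoxyphenyl)-2,3-dihydro-1H-inden-1-one (trans) | COc1ccc([C@H]2c3c(OC)cc(OC)cc3C(=O)[C@@H]2c2cc(OC)cc(OC)c2)cc1 | intermediate
7 | 3-bromo-4-hydroxybenzaldehyde | O=Cc1ccc(O)c(Br)c1 | starting material
8 | 4-methoxybenzyl chloride | COc1ccc(CCl)cc1 | starting material
9 | 3-bromo-4-[(4-methoxyphenyl)methoxy]benzaldehyde | COc1ccc(COc2ccc(C=O)cc2Br)cc1 | intermediate
10 | {3-bromo-4-[(4-methoxyphenyl)methoxy]phenyl}methanol | COc1ccc(COc2ccc(CO)cc2Br)cc1 | intermediate
11 | {3-bromo-4-[(4-methoxyphenyl)methoxy]phenyl}methyl methanesulfonate | COc1ccc(COc2ccc(COS(C)(=O)=O)cc2Br)cc1 | intermediate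
12 | {3-bromo-4-[(4-methoxyphenyl)methoxy]phenyl}methyl chloride | COc1ccc(COc2ccc(CCl)cc2Br)cc1 | intermediate
13 | {3-bromo-4-[(4-methoxyphenyl)methoxy]benzyl}magnesium chloride | COc1ccc(COc2ccc(C[Mg]Cl)cc2Br)cc1 | intermediate
14 | (1R,2S,3S)-1-{3-bromo-4-[(4-methoxyphenyl)methoxy]benzyl}-2-(3,5-dimethoxyphenyl)-4,6-dimethoxy-3-(4-methoxyphenyl)-2,3-dihydro-1H-inden-1-ol (benzyl trans to the 2-aryl group) | COc1ccc([C@H]2c3c(OC)cc(OC)cc3[C@@](O)(Cc3ccc(OCc4ccc(OC)cc4)c(Br)c3)[C@@H]2c2cc(OC)cc(OC)c2)cc1 | intermediate
15 | (1E,2S,3S)-1-{3-bromo-4-[(4-methoxyphenyl)methoxy]benzylidene}-2-(3,5-dimethoxyphenyl)-4,6-dimethoxy-3-(4-methoxyphenyl)-2,3-dihydro-1H-indene | COc1ccc([C@H]2c3c(OC)cc(OC)cc3/C(=C/c3ccc(OCc4ccc(OC)cc4)c(Br)c3)[C@@H]2c2cc(OC)cc(OC)c2)cc1 | intermediate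
16 | N,3,5-trimethoxy-N-methylbenzamide | COc1cc(OC)cc(C(=O)N(C)OC)c1 | starting material
17 | aryllithium from 15 (lithium in place of bromine) | COc1ccc([C@H]2c3c(OC)cc(OC)cc3/C(=C/c3ccc(OCc4ccc(OC)cc4)c([Li])c3)[C@@H]2c2cc(OC)cc(OC)c2)cc1 | intermediate
18 | (3,5-dimethoxyphenyl){5-[(E)-{(2S,3S)-2-(3,5-dimethoxyphenyl)-4,6-dimethoxy-3-(4-methoxyphenyl)-2,3-dihydro-1H-inden-1-ylidene}methyl]-2-[(4-methoxyphenyl)methoxy]phenyl}methanone | COc1ccc([C@H]2c3c(OC)cc(OC)cc3/C(=C/c3ccc(OCc4ccc(OC)cc4)c(C(=O)c4cc(OC)cc(OC)c4)c3)[C@@H]2c2cc(OC)cc(OC)c2)cc1 | intermediate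
19 | hydrazone of ketone 18 (C=N–NH2 in place of C=O) | COc1ccc([C@H]2c3c(OC)cc(OC)cc3/C(=C/c3ccc(OCc4ccc(OC)cc4)c(C(=NN)c4cc(OC)cc(OC)c4)c3)[C@@H]2c2cc(OC)cc(OC)c2)cc1 | intermediate
20 | diaryldiazomethane from 19 (C=N2 in place of C=N–NH2) | COc1ccc([C@H]2c3c(OC)cc(OC)cc3/C(=C/c3ccc(OCc4ccc(OC)cc4)c(C(=[N+]=[N-])c4cc(OC)cc(OC)c4)c3)[C@@H]2c2cc(OC)cc(OC)c2)cc1 | intermediate
21 | (2S,3R)-3-(3,5-dimethoxyphenyl)-5-[(E)-{(2S,3S)-2-(3,5-dimethoxyphenyl)-4,6-dimethoxy-3-(4-methoxyphenyl)-2,3-dihydro-1H-inden-1-ylidene}methyl]-2-(4-methoxyphenyl)-2,3-dihydro-1-benzofuran (cis ring) | COc1ccc([C@H]2c3c(OC)cc(OC)cc3/C(=C/c3ccc4c(c3)[C@@H](c3cc(OC)cc(OC)c3)[C@@H](c3ccc(OC)cc3)O4)[C@@H]2c2cc(OC)cc(OC)c2)cc1 | intermediate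
22 | (2R,3R)-epimer of 21 at C2 of the dihydrobenzofuran (trans ring), octamethyl ether of the target | COc1ccc([C@H]2c3c(OC)cc(OC)cc3/C(=C/c3ccc4c(c3)[C@@H](c3cc(OC)cc(OC)c3)[C@H](c3ccc(OC)cc3)O4)[C@@H]2c2cc(OC)cc(OC)c2)cc1 | intermediate
23 | 5-[(2R,3R)-5-[(E)-{(2S,3S)-2-(3,5-dihydroxyphenyl)-4,6-dihydroxy-3-(4-hydroxyphenyl)-2,3-dihydro-1H-inden-1-ylidene}methyl]-2-(4-hydroxyphenyl)-2,3-dihydro-1-benzofuran-3-yl]benzene-1,3-diol (CNP0184753.1) | Oc1ccc([C@H]2c3c(O)cc(O)cc3/C(=C/c3ccc4c(c3)[C@@H](c3cc(O)cc(O)c3)[C@H](c3ccc(O)cc3)O4)[C@@H]2c2cc(O)cc(O)c2)cc1 | target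

**Count and risks**

Total step count: 12. Longest linear sequence: 9 steps (steps 4–12 from 7; equally steps 1–3 and 7–12 from 1).

Steps most likely to fail:

Step 12. The dihydrofuran ring may open at the benzylic C2–O bond without reclosing, or the ring-opened cation may lose the C3 proton. Acid formed in the flask may move the exocyclic double bond into the five-membered carbocycle or trigger cationic cyclisation onto the neighbouring resorcinol ring. Ether cleavage may also stay incomplete. The fallback sets out from 21 and comes back at 23, and it separates the two events and replaces Lewis-acid cleavage by nucleophilic cleavage. Compound 21 would first be epimerised with substoichiometric BF3·OEt2 in CH2Cl2 at −78 °C and the trans octamethyl ether 22 isolated. The eight methyl ethers would then be removed by SN2 attack of sodium ethanethiolate on the methyl carbons (DMF, 130 °C, argon), with acidification under argon to give 23.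

Step 8. The elimination may lose regiocontrol, so that the double bond enters the ring and destroys C2, or may give E/Z mixtures; in step 7 enolisation of the 2-aryl ketone may compete with addition. The fallback sets out from 4 and comes back at 15, and it installs the resorcinol ring and the exocyclic alkene together by an oxidative Heck reaction. Grignard reagent 13 would be added to the less acidic, less hindered ketone 4 to give the tertiary alcohol (3S)-1-{3-bromo-4-[(4-methoxyphenyl)methoxy]benzyl}-4,6-dimethoxy-3-(4-methoxyphenyl)-2,3-dihydro-1H-inden-1-ol F1. Catalytic p-TsOH in toluene at 50 °C would dehydrate it under thermodynamic control to the endocyclic (1S)-3-{3-bromo-4-[(4-methoxyphenyl)methoxy]benzyl}-5,7-dimethoxy-1-(4-methoxyphenyl)-1H-indene F2. Treatment with 3,5-dimethoxyphenylboronic acid, Pd(OAc)2 (cat.), TEMPO and KF in propionic acid at rt would then deliver the aryl group to C2 anti to the existing aryl group. Because the C2 hydrogen is anti to palladium, only an exocyclic benzylic hydrogen can be eliminated syn, which should give the E-benzylidene 15 directly.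

Step 2. Enantiofacial discrimination may be poor, or hydride insertion slow, for a 1,1-diarylethene flanked by an ortho methoxy group. The fallback sets out from 1 and comes back at 4, and it forms the C3–aryl ring bond instead of the C1–C2 bond. (E)-2-(4-Methoxyphenyl)ethenylmagnesium bromide would be added to aldehyde 1 (THF, −78 °C) to give the allylic alcohol (E)-1-(2-bromo-3,5-dimethoxyphenyl)-3-(4-methoxyphenyl)prop-2-en-1-ol F3. MnO2 in CH2Cl2 would oxidise it to the chalcone (E)-1-(2-bromo-3,5-dimethoxyphenyl)-3-(4-methoxyphenyl)prop-2-en-1-one F4. Miyaura borylation (B2pin2, PdCl2(dppf), KOAc, dioxane, 90 °C) would give the boronate (E)-1-[3,5-dimethoxy-2-(4,4,5,5-tetramethyl-1,3,2-dioxaborolan-2-yl)phenyl]-3-(4-methoxyphenyl)prop-2-en-1-one F5. A rhodium-catalysed asymmetric intramolecular 1,4-addition ([RhCl(C2H4)2]2, (R)-MonoPhos, aq. K3PO4, toluene, rt; ligand antipode chosen for the S product) would then close the ring to 4.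

**Further compounds**

F0 | step 12 | none | none
F1 | step 8 | (3S)-1-{3-bromo-4-[(4-methoxyphenyl)methoxy]benzyl}-4,6-dimethoxy-3-(4-methoxyphenyl)-2,3-dihydro-1H-inden-1-ol (C1 epimer mixture) | COc1ccc([C@H]2c3c(OC)cc(OC)cc3C(O)(Cc3ccc(OCc4ccc(OC)cc4)c(Br)c3)C2)cc1
F2 | step 8 | (1S)-3-{3-bromo-4-[(4-methoxyphenyl)methoxy]benzyl}-5,7-dimethoxy-1-(4-methoxyphenyl)-1H-indene | COc1ccc([C@@H]2C=C(Cc3ccc(OCc4ccc(OC)cc4)c(Br)c3)c3cc(OC)cc(OC)c32)cc1
F3 | step 2 | (E)-1-(2-bromo-3,5-dimethoxyphenyl)-3-(4-methoxyphenyl)prop-2-en-1-ol (racemic) | COc1ccc(/C=C/C(O)c2cc(OC)cc(OC)c2Br)cc1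
F4 | step 2 | (E)-1-(2-bromo-3,5-dimethoxyphenyl)-3-(4-methoxyphenyl)prop-2-en-1-one | COc1ccc(/C=C/C(=O)c2cc(OC)cc(OC)c2Br)cc1
F5 | step 2 | (E)-1-[3,5-dimethoxy-2-(4,4,5,5-tetramethyl-1,3,2-dioxaborolan-2-yl)phenyl]-3-(4-methoxyphenyl)prop-2-en-1-one | COc1ccc(/C=C/C(=O)c2cc(OC)cc(OC)c2B2OC(C)(C)C(C)(C)O2)cc1
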